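## The problem

- Target **14** (C30H22O15) is a linear phlorethol. Five phloroglucinol-derived benzene rings A–E are joined by four diaryl ether bridges and carry eleven free phenols. There is no stereocentre and no hindered axis, so the task is one of position, not of configuration.
- Numbering used throughout: in rings B–E, C1 is the carbon that carries the oxygen of the preceding ring.
  - Ring A is a 3,5-dihydroxyphenoxy group on B-C1.
  - Ring B has OH at C2 and C4 and passes the chain on through the oxygen at C6 to C-C1.
  - Ring C has OH at C2 and C6 and passes it on through the oxygen at C4 to D-C1.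
  - Ring D repeats B. Ring E ends the chain with OH at C2, C4 and C6.
- Every bridge therefore ends at a C1 that lies between two oxygenated carbons and para to a third. This di-ortho-substituted, very electron-rich carbon is the worst case for copper- or palladium-mediated C–O coupling and is inert to SNAr.
- Both partners of each bridge, a phenol oxygen and a phloroglucinol ring carbon, are nucleophiles by nature, so one of them must be reversed in polarity.
- The chain has a direction and a sequence: ortho exit from B, para exit from C, ortho exit from D. This order must be written into the building blocks, because the oxygens and C–H positions of each unit are otherwise alike.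
- The enabling feature is that in rings B and D the bridgehead C1 has a free hydroxyl on the neighbouring C2. The unit C1–C2–OH is thus the aromatised form of an α-diazo ketone C1(=N2)–C2(=O), an o-quinone diazide. In it C1 is an electrophilic carbene carbon and the oxygen at C2 is a built-in proton acceptor. In addition, B–O–C and D–O–E are the same diaryl ether, so **14** is ring A plus two copies of one dimer.
- The free polyphenol is sensitive to air, to base and to hot acid (ether exchange through keto tautomers), so it must be released last.

## Retrosynthesis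

**14 ⇒ 13.** Nine O–CH3 bonds and one O–CH2Ph bond are cut.
- The phenols travel as ethers because the free polyphenol would not survive carbenes, bases or oxidants.
- Methyl is used on every oxygen that comes to lie next to a carbene carbon. A benzyl ether there would place a phenyl ring within reach of C1. The single benzyl group sits far away, on C4 of the outer ring.
- **13** already holds the whole skeleton. The forward reaction must cleave alkyl–O bonds completely and leave aryl–O–aryl bonds alone.

**13 ⇒ 12 + 8.** The bond between D-C1 and the oxygen on C-C4 is cut.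
- It is the most central bridge and divides five rings into three plus two.
- Its oxygen sits on a carbon with two ortho hydrogens, so the nucleophile **12** is an open phenol.
- Cutting the B–C or D–E bridge in the same sense would ask an ortho-substituted phenol to react and would set free a less hindered one, which invites further insertion.
- Ring D becomes the o-quinone diazide **8** (C1=N2, C2=O). The forward O–H insertion must prefer oxygen over ring carbon and must stop after one event.

**12 ⇒ 11 ⇒ 10 ⇒ 9 + 8.** After the benzyl group is put back (**11**) and the capping methyl on B-C2 is removed (**10**), the bond between B-C1 and the oxygen of ring A is cut in the same way.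
- The electrophile is again **8**, which shows the hidden repeat.
- The nucleophile is the simple phenol **9**, which can be used in excess.
- Three rings fall back to one dimer and one monomer.

**8 ⇒ 7 ⇒ 6.** The diazo group at C1 comes from an amine and the amine from a nitro group. The position of the nitrogen is fixed without any regiochemical question. The forward steps are a chemoselective reduction and a diazotisation.

**6 ⇒ 5 ⇒ 3 + 4.** The two C–O bonds ortho to the nitro group are cut, C6–OAr and C2–OH.
- The flanked oxygen of ring C/E is now the nucleophile. The di-ortho substitution therefore lies on the partner where SNAr tolerates it.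
- The nitro group of **4** first activates both fluorides and later becomes the leaving group at C1.
- The two fluorides of **4** are equivalent, so the first substitution has one possible product.

**3 ⇒ 2 ⇒ 1.** The benzyl group is removed from the open oxygen of hydroquinone **2**, which comes from quinone **1**. The forward reaction relies on the steric difference between the flanked and the open hydroxyl.

## Roads not taken

**Alternative 1:** the most obvious plan.
- *Cut:* all four bridges between C1 and oxygen, with C1 as an aryl halide.
- *Forward key step:* Ullmann-type coupling, for instance of **9** with 2-iodo-1,3,5-trimethoxybenzene A1 to give diphlorethol pentamethyl ether A2. This is repeated three more times with halides that each carry one orthogonally protected oxygen.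
- *Why the chosen plan is better:*
  - Bond formation at copper happens in the ring plane, between two ortho alkoxy groups on the most electron-rich type of halide, and it must succeed four times.
  - Several different differentiated halides and a deprotection between couplings are needed.
  - The repeat B–C = D–E is not used.
  - The chosen plan forms the bond on the π face of a dearomatised carbon and uses one building block twice.

**Alternative 2:**
- *Cut:* the same bonds, as C–H plus H–O.
- *Forward key step:* anodic or enzyme-like dehydrogenative coupling of phloroglucinol A3 to diphlorethol A4 and onward.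
- *Why the chosen plan is better:*
  - The phenoxyl radical carries spin on oxygen and on three ring carbons, so C–C and C–O coupling compete.
  - Each product is more easily oxidised than its precursor.
  - Nothing in the substrate can encode the ortho/para/ortho order.
  - The route would be short on paper, but it gives no control over the one thing this target demands.

**Alternative 3:**
- *Cut:* all four bridges at C1, with each ring brought in as a monomeric quinone diazide. These are 6-diazo-3,5-dimethoxycyclohexa-2,4-dien-1-one A5 for B and D, and 4-diazo-3,5-dimethoxycyclohexa-2,5-dien-1-one A6 for C and E.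
- *Forward key step:* **9** plus A5 gives 2-(3,5-dimethoxyphenoxy)-3,5-dimethoxyphenol A7. Its new ortho OH takes up A6, whose new para OH takes up A5, and so on, without protecting-group steps.
- *Why the chosen plan is better:*
  - In the second and fourth insertions the reacting phenol is ortho-substituted, while the phenol set free is as open or more open. Chain growth cannot be stopped at one unit.
  - Four untested steps would follow one another on the growing chain.
  - A6 needs nitrogen placed selectively between two methoxy groups.
  - The chosen plan keeps the carbene only for the two bridges where the open phenol is the reacting one. It gives the other two bridges to SNAr.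

Key step: step 10

Remark: **14** has no stereogenic element and its SMILES carries no stereodescriptor, so the request for a single enantiomer is met trivially.
Remark: **1**, **4** and **9** are taken as catalogue compounds.

## Steps

Step 1
Reactants: 1 2,6-dimethoxy-1,4-benzoquinone
Product: 2 2,6-dimethoxybenzene-1,4-diol
Conditions: H2 (1 atm), 10% Pd/C, EtOAc, rt; filtered under N2
Reagents that add atoms: none
Why: Catalytic hydrogenation of a p-quinone to the hydroquinone, driven by aromatisation; no other reducible group is present.

Step 2
Reactants: 2 2,6-dimethoxybenzene-1,4-diol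
Product: 3 4-(benzyloxy)-2,6-dimethoxyphenol
Conditions: BnBr (1.0 equiv), K2CO3, DMF, 0 °C to rt, N2
Reagents that add atoms: benzyl bromide, BrCc1ccccc1
Why: Williamson ether synthesis; the hydroxyl at C4 has two ortho hydrogens, whereas the one at C1 is flanked by and hydrogen-bonded to two methoxy groups, so one equivalent of halide should alkylate the open oxygen.

Step 3
Reactants: 3 4-(benzyloxy)-2,6-dimethoxyphenol; 4 1,3-difluoro-5-methoxy-2-nitrobenzene
Product: 5 5-(benzyloxy)-2-(3-fluoro-5-methoxy-2-nitrophenoxy)-1,3-dimethoxybenzene
Conditions: 4 (1.3 equiv), K2CO3, DMF, 40 °C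
Reagents that add atoms: none
Why: SNAr (addition–elimination) at a fluoride ortho to nitro, a reaction that accepts 2,6-disubstituted phenoxides; the two fluorides are equivalent, and the first aryloxy group deactivates the ring, so a small excess of 4 should keep the reaction at monosubstitution.

Step 4
Reactants: 5 5-(benzyloxy)-2-(3-fluoro-5-methoxy-2-nitrophenoxy)-1,3-dimethoxybenzene
Product: 6 3-[4-(benzyloxy)-2,6-dimethoxyphenoxy]-5-methoxy-2-nitrophenol
Conditions: KOH (aq), DMSO, 70 °C; then 1 M HCl
Reagents that add atoms: potassium hydroxide, [K+].[OH-]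
Why: Second SNAr, now with hydroxide; fluoride is by far the best nucleofuge on the ring, and the nitrophenoxide formed is inert to further attack.

Step 5
Reactants: 6 3-[4-(benzyloxy)-2,6-dimethoxyphenoxy]-5-methoxy-2-nitrophenol
Product: 7 2-amino-3-[4-(benzyloxy)-2,6-dimethoxyphenoxy]-5-methoxyphenol
Conditions: H2 (1 atm), 5% Pt(S)/C, EtOAc, rt; used at once
Reagents that add atoms: none
Why: Catalytic hydrogenation of a nitroarene over sulfided platinum, which does not hydrogenolyse benzyl ethers.

Step 6
Reactants: 7 2-amino-3-[4-(benzyloxy)-2,6-dimethoxyphenoxy]-5-methoxyphenol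
Product: 8 5-[4-(benzyloxy)-2,6-dimethoxyphenoxy]-6-diazo-3-methoxycyclohexa-2,4-dien-1-one
Conditions: t-BuONO (1.3 equiv), TFA (5 mol %), THF, 0 °C, dark; NaHCO3 wash
Reagents that add atoms: tert-butyl nitrite, CC(C)(C)ON=O
Why: Classical aprotic diazotisation of an o-aminophenol with an alkyl nitrite; the phenolic proton is lost as the diazonium group forms, which gives the neutral o-quinone diazide directly.

Step 7
Reactants: 8 5-[4-(benzyloxy)-2,6-dimethoxyphenoxy]-6-diazo-3-methoxycyclohexa-2,4-dien-1-one; 9 3,5-dimethoxyphenol
Product: 10 3-[4-(benzyloxy)-2,6-dimethoxyphenoxy]-2-(3,5-dimethoxyphenoxy)-5-methoxyphenol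
Conditions: 9 (3 equiv), Rh2(esp)2 (1 mol %), 4 Å MS, PhCF3, 60 °C, slow addition of 8, dark
Reagents that add atoms: none
Why: Proposed new method: the same Rh(II) quinoid-carbene O–H insertion as in step 10 (closest known type: Rh(II)-catalysed O–H insertion of 1,2-diazonaphthoquinones into alcohols), in which 8 loses N2 at rhodium, the hydroxyl of 9 adds to B-C1, the proton passes to the oxygen at C2 and ring B aromatises. The threefold excess and the open hydroxyl of 9 should outrun the hindered hydroxyl of 10, and the step serves as a rehearsal of the key step on a cheap phenol.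

Step 8
Reactants: 10 3-[4-(benzyloxy)-2,6-dimethoxyphenoxy]-2-(3,5-dimethoxyphenoxy)-5-methoxyphenol
Product: 11 1-[4-(benzyloxy)-2,6-dimethoxyphenoxy]-2-(3,5-dimethoxyphenoxy)-3,5-dimethoxybenzene
Conditions: MeI, K2CO3, acetone, reflux
Reagents that add atoms: iodomethane, CI
Why: Williamson methylation closes the only free hydroxyl, so that after step 9 the trimer offers a single nucleophilic site.

Step 9
Reactants: 11 1-[4-(benzyloxy)-2,6-dimethoxyphenoxy]-2-(3,5-dimethoxyphenoxy)-3,5-dimethoxybenzene
Product: 12 4-[2-(3,5-dimethoxyphenoxy)-3,5-dimethoxyphenoxy]-3,5-dimethoxyphenol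
Conditions: H2 (1 atm), 10% Pd/C, EtOAc–MeOH, rt
Reagents that add atoms: none
Why: Hydrogenolysis of the single benzyl ether; methyl ethers and diaryl ethers are inert.

Step 10
Reactants: 12 4-[2-(3,5-dimethoxyphenoxy)-3,5-dimethoxyphenoxy]-3,5-dimethoxyphenol; 8 5-[4-(benzyloxy)-2,6-dimethoxyphenoxy]-6-diazo-3-methoxycyclohexa-2,4-dien-1-one
Product: 13 3-[4-(benzyloxy)-2,6-dimethoxyphenoxy]-2-{4-[2-(3,5-dimethoxyphenoxy)-3,5-dimethoxyphenoxy]-3,5-dimethoxyphenoxy}-5-methoxyphenol
Conditions: 8 (1.3 equiv, slow addition), Rh2(esp)2 (2 mol %), 4 Å MS, PhCF3, 60 °C, dark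
Reagents that add atoms: none
Why: Proposed new method: rhodium attacks the diazo carbon of 8 (D-C1), N2 leaves, and a metal-bound quinoid carbene results whose vacant orbital belongs to the ring π system and is therefore open on both faces, although C1 lies between C2=O and the bulky aryloxy group at C6. The single free hydroxyl of 12 (on C-C4, two ortho hydrogens) adds to C1, the oxonium proton passes through a five-membered transition state to the neighbouring oxygen at C2, rhodium leaves and ring D becomes aromatic, which makes the step irreversible. The closest known reactions are the Rh(II)-catalysed O–H insertions of 1,2-diazonaphthoquinones into alcohols and of cyclic 2-diazo-1,3-dicarbonyl compounds into alcohols and phenols; what is new is a phenol as partner of a benzenoid quinone diazide and a doubly flanked carbene carbon. No ring is closed and no stereocentre is formed. Three selectivities are needed: oxygen against ring-carbon attack, which a rhodium(II) carboxylate and the internal base at C2 should favour; one insertion only, secured because the hydroxyl set free in 13 sits beside the new bulky aryloxy group, whereas that of 12 is open; and no azo coupling, since a phenol (pKa about 10) cannot protonate 8 to its reactive diazonium form (pKa about 3–4) and 8 is kept dilute. Attack of a methoxy oxygen of ring E on C1 would have to come in the ring plane, where rhodium sits, and is geometrically disfavoured. Light is excluded to suppress Wolff ring contraction, and sieves keep out water, the only competing O–H donor.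

Step 11
Reactants: 13 3-[4-(benzyloxy)-2,6-dimethoxyphenoxy]-2-{4-[2-(3,5-dimethoxyphenoxy)-3,5-dimethoxyphenoxy]-3,5-dimethoxyphenoxy}-5-methoxyphenol
Product: 14 2-[2-(4-[2-(3,5-dihydroxyphenoxy)-3,5-dihydroxyphenoxy]-3,5-dihydroxyphenoxy)-3,5-dihydroxyphenoxy]benzene-1,3,5-triol (CNP0018313.0)
Conditions: BBr3 (excess), pentamethylbenzene (5 equiv), CH2Cl2, −78 °C to rt; ice-water quench, Ar, degassed solvents
Reagents that add atoms: none
Why: Boron tribromide ether cleavage: bromide attacks the alkyl carbon of each boron-complexed ether, which is impossible at the sp2 carbons of the diaryl ether bridges. Pentamethylbenzene acts as a non-basic scavenger for the benzyl cation and keeps it off the electron-rich rings, and a cold aqueous quench avoids acid-catalysed ether exchange.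

## Compound list

1 | 2,6-dimethoxy-1,4-benzoquinone | COC1=CC(=O)C=C(OC)C1=O | starting material
2 | 2,6-dimethoxybenzene-1,4-diol | COc1cc(O)cc(OC)c1O | intermediate
3 | 4-(benzyloxy)-2,6-dimethoxyphenol | COc1cc(OCc2ccccc2)cc(OC)c1O | intermediate
4 | 1,3-difluoro-5-methoxy-2-nitrobenzene | COc1cc(F)c([N+](=O)[O-])c(F)c1 | starting material
5 | 5-(benzyloxy)-2-(3-fluoro-5-methoxy-2-nitrophenoxy)-1,3-dimethoxybenzene | COc1cc(F)c([N+](=O)[O-])c(Oc2c(OC)cc(OCc3ccccc3)cc2OC)c1 | intermediate
6 | 3-[4-(benzyloxy)-2,6-dimethoxyphenoxy]-5-methoxy-2-nitrophenol | COc1cc(O)c([N+](=O)[O-])c(Oc2c(OC)cc(OCc3ccccc3)cc2OC)c1 | intermediate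
7 | 2-amino-3-[4-(benzyloxy)-2,6-dimethoxyphenoxy]-5-methoxyphenol | COc1cc(O)c(N)c(Oc2c(OC)cc(OCc3ccccc3)cc2OC)c1 | intermediate
8 | 5-[4-(benzyloxy)-2,6-dimethoxyphenoxy]-6-diazo-3-methoxycyclohexa-2,4-dien-1-one | COC1=CC(=O)C(=[N+]=[N-])C(Oc2c(OC)cc(OCc3ccccc3)cc2OC)=C1 | intermediate
9 | 3,5-dimethoxyphenol | COc1cc(O)cc(OC)c1 | starting material
10 | 3-[4-(benzyloxy)-2,6-dimethoxyphenoxy]-2-(3,5-dimethoxyphenoxy)-5-methoxyphenol | COc1cc(O)c(Oc2cc(OC)cc(OC)c2)c(Oc2c(OC)cc(OCc3ccccc3)cc2OC)c1 | intermediate
11 | 1-[4-(benzyloxy)-2,6-dimethoxyphenoxy]-2-(3,5-dimethoxyphenoxy)-3,5-dimethoxybenzene | COc1cc(OC)c(Oc2cc(OC)cc(OC)c2)c(Oc2c(OC)cc(OCc3ccccc3)cc2OC)c1 | intermediate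
12 | 4-[2-(3,5-dimethoxyphenoxy)-3,5-dimethoxyphenoxy]-3,5-dimethoxyphenol | COc1cc(OC)c(Oc2cc(OC)cc(OC)c2)c(Oc2c(OC)cc(O)cc2OC)c1 | intermediate
13 | 3-[4-(benzyloxy)-2,6-dimethoxyphenoxy]-2-{4-[2-(3,5-dimethoxyphenoxy)-3,5-dimethoxyphenoxy]-3,5-dimethoxyphenoxy}-5-methoxyphenol | COc1cc(OC)cc(Oc2c(OC)cc(OC)cc2Oc2c(OC)cc(Oc3c(O)cc(OC)cc3Oc3c(OC)cc(OCc4ccccc4)cc3OC)cc2OC)c1 | intermediate
14 | 2-[2-(4-[2-(3,5-dihydroxyphenoxy)-3,5-dihydroxyphenoxy]-3,5-dihydroxyphenoxy)-3,5-dihydroxyphenoxy]benzene-1,3,5-triol | Oc1cc(O)cc(Oc2c(O)cc(O)cc2Oc2c(O)cc(Oc3c(O)cc(O)cc3Oc3c(O)cc(O)cc3O)cc2O)c1 | target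

## Step count and least certain steps

Total: 11 steps. Longest linear sequence: 11 steps (**1** to **14**). The only convergence is the second use of **8**.

**Step 10 (key step).**
- *Risk:* carbene formation at the flanked diazo carbon may be slow, so that thermal Wolff ring contraction or azine formation takes over. Alternatively the carbene may be captured by an activated ring carbon of **12** instead of its oxygen.
- *Fallback (known chemistry, from 6 back to 14):*
  1. **6** is O-methylated (MeI, K2CO3) to the nitro ether 1-[4-(benzyloxy)-2,6-dimethoxyphenoxy]-3,5-dimethoxy-2-nitrobenzene F1.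
  2. F1 is hydrogenated over Pt(S)/C to the aniline F2.
  3. F2 is converted by Sandmeyer-type iodination (t-BuONO, TsOH, KI, MeCN) into the aryl iodide F3.
  4. An Ullmann-type coupling of F3 with **12** (CuI, picolinic acid, K3PO4, DMSO, 100 °C) gives the fully alkylated pentamer F4.
  5. The conditions of step 11 convert F4 into **14**.

**Step 7.**
- *Risk:* ring-carbon attack is more probable here than in step 10, because **9** has three unsubstituted, triply activated positions. These could take up the carbene or couple with the diazo group.
- *Fallback (known chemistry, reversed roles, from 6 back to 11):*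
  1. **6** is taken through F1 and F2 as above.
  2. F2 is diazotised and hydroxylated (NaNO2, H2SO4; then Cu2O, Cu(NO3)2, H2O) to the flanked phenol 2-[4-(benzyloxy)-2,6-dimethoxyphenoxy]-4,6-dimethoxyphenol F5.
  3. Chan–Lam coupling of F5 with 3,5-dimethoxyphenylboronic acid (Cu(OAc)2, pyridine, 4 Å MS, air, CH2Cl2) gives **11**.

**Step 6.**
- *Risk:* the very electron-rich o-aminophenol may be oxidised by the nitrite to a quinone imine instead of being diazotised, or the outer ring may be nitrosated.
- *Fallback (from 5 back to 8, avoiding the aminophenol and omitting step 4):*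
  1. **5** is hydrogenated over Pt(S)/C to the fluoroaniline F6.
  2. F6 is diazotised (t-BuONO, HBF4·OEt2, MeCN, −20 °C) to the diazonium tetrafluoroborate F7.
  3. F7 is stirred with aqueous NaHCO3/CH2Cl2. Water displaces the fluoride activated by the ortho diazonium group and gives **8**.

**Step 2.**
- *Risk:* loss of site selectivity, double alkylation, or re-oxidation of the hydroquinone by air under base.
- *Fallback (from 2 back to 3):*
  1. **2** is benzylated twice (BnBr in excess, K2CO3, DMF) to 2,5-bis(benzyloxy)-1,3-dimethoxybenzene F8.
  2. The central ether of the 1,2,3-trioxygenated array is cleaved selectively with one equivalent of BCl3 at −78 °C. Chelation by the flanking methoxy groups and relief of strain direct the cleavage, which gives **3**.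

**Step 11.**
- *Risk:* incomplete cleavage among nine methyl ethers, transfer of the benzyl cation to a ring carbon, acid-catalysed ether exchange during the quench, and air oxidation during isolation.
- *Fallback (from 13 back to 14):*
  1. The benzyl group of **13** is removed first by hydrogenolysis (H2, Pd/C) to the diol F9.
  2. F9 is demethylated with BBr3.
  3. The crude polyphenol is acetylated (Ac2O, pyridine) to the undecaacetate F10, which can be purified on silica.
  4. Catalytic NaOMe in degassed MeOH at 0 °C, followed by acidic resin, releases **14**.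

## Further compounds

F1 | step 10 | 1-[4-(benzyloxy)-2,6-dimethoxyphenoxy]-3,5-dimethoxy-2-nitrobenzene | COc1cc(OC)c([N+](=O)[O-])c(Oc2c(OC)cc(OCc3ccccc3)cc2OC)c1
F2 | step 10 | 2-[4-(benzyloxy)-2,6-dimethoxyphenoxy]-4,6-dimethoxyaniline | COc1cc(OC)c(N)c(Oc2c(OC)cc(OCc3ccccc3)cc2OC)c1
F3 | step 10 | 1-[4-(benzyloxy)-2,6-dimethoxyphenoxy]-2-iodo-3,5-dimethoxybenzene | COc1cc(OC)c(I)c(Oc2c(OC)cc(OCc3ccccc3)cc2OC)c1
F4 | step 10 | decamethyl monobenzyl ether of 14 (13 with OMe at D-C2) | COc1cc(OC)cc(Oc2c(OC)cc(OC)cc2Oc2c(OC)cc(Oc3c(OC)cc(OC)cc3Oc3c(OC)cc(OCc4ccccc4)cc3OC)cc2OC)c1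
F5 | step 7 | 2-[4-(benzyloxy)-2,6-dimethoxyphenoxy]-4,6-dimethoxyphenol | COc1cc(OC)c(O)c(Oc2c(OC)cc(OCc3ccccc3)cc2OC)c1
F6 | step 6 | 2-[4-(benzyloxy)-2,6-dimethoxyphenoxy]-6-fluoro-4-methoxyaniline | COc1cc(F)c(N)c(Oc2c(OC)cc(OCc3ccccc3)cc2OC)c1
F7 | step 6 | 2-[4-(benzyloxy)-2,6-dimethoxyphenoxy]-6-fluoro-4-methoxybenzenediazonium tetrafluoroborate | COc1cc(F)c([N+]#N)c(Oc2c(OC)cc(OCc3ccccc3)cc2OC)c1.F[B-](F)(F)F
F8 | step 2 | 2,5-bis(benzyloxy)-1,3-dimethoxybenzene | COc1cc(OCc2ccccc2)cc(OC)c1OCc1ccccc1
F9 | step 11 | debenzylated 13 (free OH at D-C2 and E-C4) | COc1cc(OC)cc(Oc2c(OC)cc(OC)cc2Oc2c(OC)cc(Oc3c(O)cc(OC)cc3Oc3c(OC)cc(O)cc3OC)cc2OC)c1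
F10 | step 11 | undecaacetate of 14 | CC(=O)Oc1cc(OC(C)=O)cc(Oc2c(OC(C)=O)cc(OC(C)=O)cc2Oc2c(OC(C)=O)cc(Oc3c(OC(C)=O)cc(OC(C)=O)cc3Oc3c(OC(C)=O)cc(OC(C)=O)cc3OC(C)=O)cc2OC(C)=O)c1
A1 | alternative 1 | 2-iodo-1,3,5-trimethoxybenzene | COc1cc(OC)c(I)c(OC)c1
A2 | alternative 1 | 2-(3,5-dimethoxyphenoxy)-1,3,5-trimethoxybenzene (diphlorethol pentamethyl ether) | COc1cc(OC)cc(Oc2c(OC)cc(OC)cc2OC)c1
A3 | alternative 2 | phloroglucinol | Oc1cc(O)cc(O)c1
A4 | alternative 2 | 2-(3,5-dihydroxyphenoxy)benzene-1,3,5-triol (diphlorethol) | Oc1cc(O)cc(Oc2c(O)cc(O)cc2O)c1
A5 | alternative 3 | 6-diazo-3,5-dimethoxycyclohexa-2,4-dien-1-one | COC1=CC(=O)C(=[N+]=[N-])C(OC)=C1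
A6 | alternative 3 | 4-diazo-3,5-dimethoxycyclohexa-2,5-dien-1-one | COC1=CC(=O)C=C(OC)C1=[N+]=[N-]
A7 | alternative 3 | 2-(3,5-dimethoxyphenoxy)-3,5-dimethoxyphenol | COc1cc(OC)cc(Oc2c(O)cc(OC)cc2OC)c1
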